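The plan rests on cutting ring A at two adjacent bonds: the C6–O diaryl ether bond and the C1–CO2H bond. Ring A carries O (C6), carboxyl (C1) and O (C2) on three neighbouring carbons, the pattern a 3-alkoxyaryne delivers when a nucleophile adds remote from the alkoxy group and an electrophile is taken up beside it. In one operation a C1–C6 aryne, released from a 2-silylaryl triflate, is attacked by the ring B phenoxide and the resulting C1 anion is carboxylated by CO2. The precursor is 3-(methoxymethoxy)-4-prenyl-2-(trimethylsilyl)phenyl triflate; its partner is a ring B phenol carrying only MOM ethers.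

Key step: step 11

Remark: the target has no stereocentre. Ring A is numbered C1 (carboxyl), C2 (OH), C3 (prenyl), C6 (aryloxy); prenyl means 3-methylbut-2-enyl. The ring B phenol is taken as its potassium salt made with KH, so that no protic by-product enters the key step. It is built by directed metalation from 3-hydroxy-5-methylbenzoic acid (assumed purchasable), which avoids any selective protection.

Step 1
Reactants: 1 4-bromoresorcinol
Product: 2 2-bromo-5-(triisopropylsilyloxy)phenol
Conditions: TIPSCl (1.0 equiv), imidazole, CH2Cl2, 0 °C → rt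
Reagents that add atoms: chlorotriisopropylsilane, CC(C)[Si](Cl)(C(C)C)C(C)C
Why: Sterically controlled silylation of a phenol with a bulky silyl chloride under imidazole catalysis should take the hydroxyl para to bromine, because the other one is flanked by bromine and weakened as a nucleophile by its O–H···Br contact.

Step 2
Reactants: 2 2-bromo-5-(triisopropylsilyloxy)phenol
Product: 3 1-bromo-2-(methoxymethoxy)-4-(triisopropylsilyloxy)benzene
Conditions: MOMCl, i-Pr2NEt, CH2Cl2, 0 °C → rt
Reagents that add atoms: chloromethyl methyl ether, COCCl
Why: Williamson-type acetal ether formation on the remaining phenol with an amine base that leaves the aryl silyl ether in place.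

Step 3
Reactants: 3 1-bromo-2-(methoxymethoxy)-4-(triisopropylsilyloxy)benzene; 4 prenyl bromide
Product: 7 2-(methoxymethoxy)-1-(3-methylbut-2-enyl)-4-(triisopropylsilyloxy)benzene, via aryllithium 5 (not isolated), via arylcopper 6 (not isolated)
Conditions: n-BuLi, THF, −78 °C; CuBr·SMe2, −78 → −40 °C; then 4, −40 → 0 °C
Reagents that add atoms: none
Why: Bromine–lithium exchange followed by copper-mediated allylic substitution should work because exchange at −78 °C outruns attack on the silyl and acetal groups and the arylcopper couples with the primary allylic bromide at its unhindered terminus to give the linear prenyl arene.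

Step 4
Reactants: 7 2-(methoxymethoxy)-1-(3-methylbut-2-enyl)-4-(triisopropylsilyloxy)benzene
Product: 8 3-(methoxymethoxy)-4-(3-methylbut-2-enyl)phenol
Conditions: TBAF, THF, 0 °C; aq. NH4Cl
Reagents that add atoms: none
Why: Fluoride-mediated desilylation driven by the Si–F bond frees the phenol while the acetal and the alkene are untouched.

Step 5
Reactants: 8 3-(methoxymethoxy)-4-(3-methylbut-2-enyl)phenol
Product: 9 3-(methoxymethoxy)-4-(3-methylbut-2-enyl)phenyl N-isopropylcarbamate
Conditions: i-PrNCO, Et3N (cat.), CH2Cl2, rt
Reagents that add atoms: isopropyl isocyanate, CC(C)N=C=O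
Why: Base-catalysed addition of a phenol to an isocyanate installs a strong ortho-directing carbamate that can later be removed under mild amine conditions.

Step 6
Reactants: 9 3-(methoxymethoxy)-4-(3-methylbut-2-enyl)phenyl N-isopropylcarbamate
Product: 13 3-(methoxymethoxy)-4-(3-methylbut-2-enyl)-2-(trimethylsilyl)phenyl N-isopropylcarbamate, via N-silyl carbamate 10 (not isolated), via ortho-lithiated carbamate 11 (not isolated), via N-silyl C-silyl carbamate 12 (not isolated)
Conditions: TBSOTf, TMEDA, Et2O, 0 °C → rt; n-BuLi, TMEDA, −78 °C; TMSCl, −78 °C → rt; cold aq. citric acid work-up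
Reagents that add atoms: chlorotrimethylsilane, C[Si](C)(C)Cl
Why: Directed ortho-metalation should succeed because, after transient N-silylation, the carbamate and the OMOM group together direct n-BuLi to the single ring CH between them faster than to the prenyl CH2 at −78 °C, and the aryllithium is silylated before acyl migration can occur, the N-silyl group being lost on work-up.

Step 7
Reactants: 13 3-(methoxymethoxy)-4-(3-methylbut-2-enyl)-2-(trimethylsilyl)phenyl N-isopropylcarbamate
Product: 15 3-(methoxymethoxy)-4-(3-methylbut-2-enyl)-2-(trimethylsilyl)phenyl trifluoromethanesulfonate, via silyl phenol 14 (not isolated)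
Conditions: Et2NH, DBU, MeCN, 40 °C; then PhNTf2, rt
Reagents that add atoms: N-phenylbis(trifluoromethanesulfonimide), O=S(=O)(N(c1ccccc1)S(=O)(=O)C(F)(F)F)C(F)(F)F
Why: Amine-induced E1cB cleavage of the N-monosubstituted carbamate, with Et2NH scavenging the isocyanate, followed by sulfonylation of the phenoxide in the same flask is the standard close of the carbamate route to ortho-silylaryl triflates.

Step 8
Reactants: 16 3-hydroxy-5-methylbenzoic acid
Product: 17 3-(hydroxymethyl)-5-methylphenol
Conditions: BH3·THF, THF, 0 °C → rt; MeOH, then aqueous work-up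
Reagents that add atoms: none
Why: Borane reduction of a carboxylic acid through its acyloxyborane is chemoselective and tolerates the free phenol.

Step 9
Reactants: 17 3-(hydroxymethyl)-5-methylphenol
Product: 18 1-(methoxymethoxy)-3-[(methoxymethoxy)methyl]-5-methylbenzene
Conditions: NaH, MOMCl (excess), THF/DMF, 0 °C → rt
Reagents that add atoms: chloromethyl methyl ether, COCCl
Why: Double Williamson-type acetal ether formation needs no selectivity because both hydroxyl groups are to be protected.

Step 10
Reactants: 18 1-(methoxymethoxy)-3-[(methoxymethoxy)methyl]-5-methylbenzene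
Product: 21 2-(methoxymethoxy)-6-[(methoxymethoxy)methyl]-4-methylphenol, via aryllithium 19 (not isolated), via dimethyl boronate 20 (not isolated)
Conditions: n-BuLi, THF, 0 °C; B(OMe)3, −78 °C → rt; 30% H2O2, aq. NaOH, 0 °C → rt
Reagents that add atoms: hydrogen peroxide, OO
Why: Cooperative directed ortho-metalation at the only CH flanked by the OMOM and CH2OMOM groups, borylation and alkaline peroxide oxidation of the C–B bond should place the phenol between the two protected oxygens and para to the methyl group.

Step 11
Reactants: 15 3-(methoxymethoxy)-4-(3-methylbut-2-enyl)-2-(trimethylsilyl)phenyl trifluoromethanesulfonate; 21 2-(methoxymethoxy)-6-[(methoxymethoxy)methyl]-4-methylphenol; 22 carbon dioxide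
Product: 26 2-(methoxymethoxy)-6-[2-(methoxymethoxy)-6-[(methoxymethoxy)methyl]-4-methylphenoxy]-3-(3-methylbut-2-enyl)benzoic acid, via potassium phenoxide 23 (not isolated), via aryne 24 (not isolated), via aryl anion 25 (not isolated)
Conditions: 21 (1.5 equiv), KH, THF, 0 °C; then KF, 18-crown-6, CO2 (1–3 bar), slow addition of 15, 0 °C → rt; cold aq. citric acid to pH 3
Reagents that add atoms: none
Why: Proposed new method: Fluoride attacks the trimethylsilyl group of 15 and triflate departs, giving aryne 24 with its triple bond between C1 and C6 of ring A; phenoxide 23 adds at C6, the aryne carbon remote from the C2 OMOM group, and the C1 aryl anion 25 so formed is trapped by dissolved CO2 as the carboxylate. The closest known reaction types are the three-component couplings of arynes with amines or imines and CO2, and the fluoride-mediated O-arylation of phenols by silylaryl triflates; a phenoxide has not been combined with CO2 in this way. No ring is closed and no stereocentre is formed. The regioselectivity the step needs is secured by the C2 alkoxy group, which polarises and distorts the aryne as in 3-methoxybenzyne, so that the nucleophile enters at the distal carbon and the charge develops beside the C–O bond. Carboxylation must outrun protonation, which is secured by the hydride-derived phenoxide free of protic by-products, ether-only protection of ring B, THF as solvent and a CO2-saturated medium, while the substituted ortho and para positions of phenoxide 23 leave it no site for carboxylation on its own ring. The phenoxide is used in excess and the triflate is added slowly so that the hindered product carboxylate does not compete for the aryne.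

Step 12
Reactants: 26 2-(methoxymethoxy)-6-[2-(methoxymethoxy)-6-[(methoxymethoxy)methyl]-4-methylphenoxy]-3-(3-methylbut-2-enyl)benzoic acid
Product: 27 2-hydroxy-6-[2-hydroxy-6-(hydroxymethyl)-4-methylphenoxy]-3-(3-methylbut-2-enyl)benzoic acid
Conditions: ZnBr2, n-PrSH, CH2Cl2, 0 °C → rt (short contact); aq. citric acid work-up
Reagents that add atoms: none
Why: Lewis acid-assisted acetal cleavage with a soft thiol nucleophile should remove all three MOM ethers, two on phenols and one on the benzylic alcohol, because ZnBr2 activates each O–CH2–O unit and the thiol captures the methoxymethyl fragment without the strong Brønsted acid that would close the prenyl group onto the C2 phenol.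

Compound list
1 | 4-bromoresorcinol (4-bromobenzene-1,3-diol) | Oc1ccc(Br)c(O)c1 | starting material
2 | 2-bromo-5-(triisopropylsilyloxy)phenol | Oc1cc(O[Si](C(C)C)(C(C)C)C(C)C)ccc1Br | intermediate
3 | 1-bromo-2-(methoxymethoxy)-4-(triisopropylsilyloxy)benzene | COCOc1cc(O[Si](C(C)C)(C(C)C)C(C)C)ccc1Br | intermediate
4 | prenyl bromide (1-bromo-3-methylbut-2-ene) | CC(C)=CCBr | starting material
5 | 2-(methoxymethoxy)-4-(triisopropylsilyloxy)phenyllithium (not isolated) | COCOc1cc(O[Si](C(C)C)(C(C)C)C(C)C)ccc1[Li] | intermediate
6 | 2-(methoxymethoxy)-4-(triisopropylsilyloxy)phenylcopper (not isolated) | COCOc1cc(O[Si](C(C)C)(C(C)C)C(C)C)ccc1[Cu] | intermediate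
7 | 2-(methoxymethoxy)-1-(3-methylbut-2-enyl)-4-(triisopropylsilyloxy)benzene | COCOc1cc(O[Si](C(C)C)(C(C)C)C(C)C)ccc1CC=C(C)C | intermediate
8 | 3-(methoxymethoxy)-4-(3-methylbut-2-enyl)phenol | COCOc1cc(O)ccc1CC=C(C)C | intermediate
9 | 3-(methoxymethoxy)-4-(3-methylbut-2-enyl)phenyl N-isopropylcarbamate | COCOc1cc(OC(=O)NC(C)C)ccc1CC=C(C)C | intermediate
10 | N-(tert-butyldimethylsilyl) derivative of carbamate 9 (not isolated) | COCOc1cc(OC(=O)N(C(C)C)[Si](C)(C)C(C)(C)C)ccc1CC=C(C)C | intermediate
11 | 10 lithiated at the ring carbon between the two oxygens (not isolated) | COCOc1c([Li])c(OC(=O)N(C(C)C)[Si](C)(C)C(C)(C)C)ccc1CC=C(C)C | intermediate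
12 | N-(tert-butyldimethylsilyl) derivative of carbamate 13 (not isolated) | COCOc1c([Si](C)(C)C)c(OC(=O)N(C(C)C)[Si](C)(C)C(C)(C)C)ccc1CC=C(C)C | intermediate
13 | 3-(methoxymethoxy)-4-(3-methylbut-2-enyl)-2-(trimethylsilyl)phenyl N-isopropylcarbamate | COCOc1c([Si](C)(C)C)c(OC(=O)NC(C)C)ccc1CC=C(C)C | intermediate
14 | 3-(methoxymethoxy)-4-(3-methylbut-2-enyl)-2-(trimethylsilyl)phenol (not isolated) | COCOc1c([Si](C)(C)C)c(O)ccc1CC=C(C)C | intermediate
15 | 3-(methoxymethoxy)-4-(3-methylbut-2-enyl)-2-(trimethylsilyl)phenyl trifluoromethanesulfonate | CC(C)=CCc1ccc(OS(=O)(=O)C(F)(F)F)c([Si](C)(C)C)c1OCOC | intermediate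
16 | 3-hydroxy-5-methylbenzoic acid | Cc1cc(O)cc(C(=O)O)c1 | starting material
17 | 3-(hydroxymethyl)-5-methylphenol | Cc1cc(O)cc(CO)c1 | intermediate
18 | 1-(methoxymethoxy)-3-[(methoxymethoxy)methyl]-5-methylbenzene | COCOCc1cc(C)cc(OCOC)c1 | intermediate
19 | 2-(methoxymethoxy)-6-[(methoxymethoxy)methyl]-4-methylphenyllithium (not isolated) | COCOCc1cc(C)cc(OCOC)c1[Li] | intermediate
20 | dimethyl 2-(methoxymethoxy)-6-[(methoxymethoxy)methyl]-4-methylphenylboronate (not isolated) | COCOCc1cc(C)cc(OCOC)c1B(OC)OC | intermediate
21 | 2-(methoxymethoxy)-6-[(methoxymethoxy)methyl]-4-methylphenol | COCOCc1cc(C)cc(OCOC)c1O | intermediate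
22 | carbon dioxide | O=C=O | starting material
23 | potassium 2-(methoxymethoxy)-6-[(methoxymethoxy)methyl]-4-methylphenoxide (not isolated) | COCOCc1cc(C)cc(OCOC)c1[O-].[K+] | intermediate
24 | 3-(methoxymethoxy)-4-(3-methylbut-2-enyl)benzyne, triple bond between C1 and C6 of ring A (not isolated) | CC(C)=CCC1=C(OCOC)C#CC=C1 | intermediate
25 | C1 arylpotassium formed by addition of 23 to C6 of 24 (not isolated) | CC(C)=CCc1ccc(Oc2c(OCOC)cc(C)cc2COCOC)c([K])c1OCOC | intermediate
26 | 2-(methoxymethoxy)-6-[2-(methoxymethoxy)-6-[(methoxymethoxy)methyl]-4-methylphenoxy]-3-(3-methylbut-2-enyl)benzoic acid | CC(C)=CCc1ccc(Oc2c(OCOC)cc(C)cc2COCOC)c(C(=O)O)c1OCOC | intermediate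
27 | 2-hydroxy-6-[2-hydroxy-6-(hydroxymethyl)-4-methylphenoxy]-3-(3-methylbut-2-enyl)benzoic acid | CC(C)=CCc1ccc(Oc2c(O)cc(C)cc2CO)c(C(=O)O)c1O | target

Total step count: 12 (ring A fragment: steps 1–7; ring B fragment: steps 8–10; union: step 11; unmasking: step 12).
Longest linear sequence: 9 steps (steps 1–7, 11, 12).

The three steps most likely to fail, each with its fallback

First risk, step 11: the C1 aryl anion may be protonated faster than it is carboxylated, or the phenoxide may be held back as its carbonate so that the aryne is consumed by the product carboxylate or by fluoride. The fallback for step 11 uses two known operations and sets out from 15 and 21. CsF in MeCN at rt effects the established O-arylation of the free phenol by the aryne, with the same regiochemistry, and should give 1-[2-(methoxymethoxy)-6-[(methoxymethoxy)methyl]-4-methylphenoxy]-3-(methoxymethoxy)-4-(3-methylbut-2-enyl)benzene F1. Directed ortho-lithiation of the ring A CH flanked by the aryloxy and OMOM groups of this ether (n-BuLi, TMEDA, THF, −78 °C) and a quench with 22 then brings the fallback back to the route at 26.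

Second risk, step 6: deprotonation of the benzylic and allylic CH2 of the prenyl group beside the OMOM group may compete with ring lithiation, or the carbamoyl group may migrate to carbon before silylation. The fallback for step 6 brings in silicon before the prenyl group exists and uses an amide base that leaves the aryl bromide alone; it sets out from 3. TBAF in THF should give 4-bromo-3-(methoxymethoxy)phenol F2. ClC(O)NEt2 with K2CO3 in MeCN should convert it into 4-bromo-3-(methoxymethoxy)phenyl N,N-diethylcarbamate F3. LiN(i-Pr)2 with TMSCl present (THF, −78 °C, in situ trapping) should silylate the CH between the two oxygens to give 4-bromo-3-(methoxymethoxy)-2-(trimethylsilyl)phenyl N,N-diethylcarbamate F4. Bromine–lithium exchange, transmetalation with CuBr·SMe2 and allylation with 4 under the conditions of step 3 should then give 3-(methoxymethoxy)-4-(3-methylbut-2-enyl)-2-(trimethylsilyl)phenyl N,N-diethylcarbamate F5. LiAlH4 in THF cleaves the carbamate, and the fallback comes back to the route at 14, which is triflated with PhNTf2 and DBU as in the second stage of step 7 to give 15.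

Third risk, step 12: the hindered C2 acetal of ring A may be removed incompletely, the thiol may capture the ring B benzylic position, or acid may close the prenyl group onto the freed C2 phenol and cause loss of CO2 from the electron-rich salicylic acid. The fallback for step 12 masks the acid and uses thiol-free Brønsted acetal exchange; it sets out from 26. Allyl bromide and K2CO3 in DMF should give allyl 2-(methoxymethoxy)-6-[2-(methoxymethoxy)-6-[(methoxymethoxy)methyl]-4-methylphenoxy]-3-(3-methylbut-2-enyl)benzoate F6. Methanolic HCl (from AcCl in MeOH, 0 °C → rt) should remove the three MOM groups to give allyl 2-hydroxy-6-[2-hydroxy-6-(hydroxymethyl)-4-methylphenoxy]-3-(3-methylbut-2-enyl)benzoate F7. Pd(PPh3)4 with morpholine in THF at rt then removes the allyl group, and the fallback comes back to the route at 27.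

Further compounds
F1 | step 11 | 1-[2-(methoxymethoxy)-6-[(methoxymethoxy)methyl]-4-methylphenoxy]-3-(methoxymethoxy)-4-(3-methylbut-2-enyl)benzene | CC(C)=CCc1ccc(Oc2c(OCOC)cc(C)cc2COCOC)cc1OCOC
F2 | step 6 | 4-bromo-3-(methoxymethoxy)phenol | COCOc1cc(O)ccc1Br
F3 | step 6 | 4-bromo-3-(methoxymethoxy)phenyl N,N-diethylcarbamate | CCN(CC)C(=O)Oc1ccc(Br)c(OCOC)c1
F4 | step 6 | 4-bromo-3-(methoxymethoxy)-2-(trimethylsilyl)phenyl N,N-diethylcarbamate | CCN(CC)C(=O)Oc1ccc(Br)c(OCOC)c1[Si](C)(C)C
F5 | step 6 | 3-(methoxymethoxy)-4-(3-methylbut-2-enyl)-2-(trimethylsilyl)phenyl N,N-diethylcarbamate | CCN(CC)C(=O)Oc1ccc(CC=C(C)C)c(OCOC)c1[Si](C)(C)C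
F6 | step 12 | allyl 2-(methoxymethoxy)-6-[2-(methoxymethoxy)-6-[(methoxymethoxy)methyl]-4-methylphenoxy]-3-(3-methylbut-2-enyl)benzoate | C=CCOC(=O)c1c(Oc2c(OCOC)cc(C)cc2COCOC)ccc(CC=C(C)C)c1OCOC
F7 | step 12 | allyl 2-hydroxy-6-[2-hydroxy-6-(hydroxymethyl)-4-methylphenoxy]-3-(3-methylbut-2-enyl)benzoate | C=CCOC(=O)c1c(Oc2c(O)cc(C)cc2CO)ccc(CC=C(C)C)c1O
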